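**Retrosynthetic overview**

- The target is 3,7,4'-trihydroxy-3'-methoxyflavone (geraldol) carrying three O-sulfate groups, with no stereocentre. The sulfates go on last, onto the free triol; the triol comes from a 7,4'-dibenzyl flavonol, and its 3-OH from a 3-bromide by borylation and oxidation.
- The strategy rests on one feature of ring C (O1–C2–C3–C4–C4a–C8a): C3 lies between the aryl-bearing C2 and the carbonyl carbon C4 and carries only a heteroatom. Cutting out C3 (bonds C2–C3 and C3–C4) contracts ring C to the furan ring of a 2-aryl-3-siloxybenzofuran, and C3 becomes the carbon of dibromocarbene from bromoform.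
- The siloxybenzofuran comes from 6-(benzyloxy)benzofuran-3(2H)-one by palladium-catalysed α-arylation (bond C2–C1') with benzyl-protected 4-bromo-2-methoxyphenol, with O-silylation in the same flask.
- Ring order: rings A and B are bought as arenes, ring A already fused to the five-membered furanone. Ring C is made last, by one-carbon expansion of that furanone ring.

Key step: step 4

Assumption: the target is drawn as the free tris(hydrogen sulfate), a strong and hydrolytically labile acid. The stable trisodium salt is therefore isolated first, and the acid form is released from it only in the last step, in cold water.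

**Route**

Step 1
Reactants: 1 6-hydroxybenzofuran-3(2H)-one
Product: 2 6-(benzyloxy)benzofuran-3(2H)-one
Conditions: BnBr (1.05 equiv), K2CO3, DMF, 0 °C → rt
Reagents that add atoms: benzyl bromide, BrCc1ccccc1
Why: Williamson etherification; the 6-OH, para to the ketone, is far more acidic than the C2 methylene, so K2CO3 at room temperature should alkylate oxygen only and leave the enolisable ketone untouched.

Step 2
Reactants: 3 4-bromo-2-methoxyphenol
Product: 4 1-(benzyloxy)-4-bromo-2-methoxybenzene
Conditions: BnBr, K2CO3, acetone, reflux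
Reagents that add atoms: benzyl bromide, BrCc1ccccc1
Why: Williamson etherification of a simple phenol; the benzyl ether masks the future 4'-OH against the strong bases of steps 3 and 4 and leaves together with the ring A benzyl group in one hydrogenolysis.

Step 3
Reactants: 2 6-(benzyloxy)benzofuran-3(2H)-one; 4 1-(benzyloxy)-4-bromo-2-methoxybenzene
Product: 6 6-(benzyloxy)-2-[4-(benzyloxy)-3-methoxyphenyl]-3-[(tert-butyldimethylsilyl)oxy]benzofuran, via sodium benzofuran-3-olate 5 (not isolated)
Conditions: Pd2(dba)3 (cat.), XPhos, NaOtBu (2.3 equiv), toluene/THF, 70 °C, argon; then TBSOTf, 0 °C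
Reagents that add atoms: tert-butyldimethylsilyl trifluoromethanesulfonate, CC(C)(C)[Si](C)(C)OS(=O)(=O)C(F)(F)F
Why: Buchwald–Hartwig α-arylation of a ketone enolate, in which the aryl palladium enolate of the bulky biarylphosphine reductively eliminates to form C2–C1'; the product is at once deprotonated to the aromatic benzofuran-3-olate 5, which is too hindered and too stabilised for a second arylation and is O-silylated in the same flask, so that the air-sensitive 2-aryl-3-coumaranone is never handled.

Step 4
Reactants: 6 6-(benzyloxy)-2-[4-(benzyloxy)-3-methoxyphenyl]-3-[(tert-butyldimethylsilyl)oxy]benzofuran; 7 bromoform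
Product: 10 7,4'-bis(benzyloxy)-3-bromo-3'-methoxyflavone, via dibromocyclopropane adduct 8 (not isolated), via 4-siloxyflavylium bromide 9 (not isolated)
Conditions: KOtBu (3 equiv, solid, in portions), toluene/hexane, −20 °C → rt (then 50 °C if 8 persists)
Reagents that add atoms: none
Why: α-Elimination of HBr from bromoform by KOtBu releases dibromocarbene, an electrophile for which the only strongly nucleophilic alkene in 6 is the tetrasubstituted enol ether bond C2=C3 (O1 on one carbon, the siloxy oxygen on the other), and concerted syn [2+1] addition there should give the cis-fused dibromocyclopropane 8. Since the three-membered ring is fused to a five-membered ring, the disrotatory cyclopropyl-to-allyl opening (Woodward–Hoffmann–DePuy) can only break the shared bond, the former C2–C3, while the endo bromide leaves with the help of the lone pairs on O1 and on the siloxy oxygen; the resulting 4-siloxyflavylium bromide 9 gives up its silyl group to bromide or tert-butoxide and becomes the 4-pyranone. Ring C is thus not closed by a cyclisation but arises from the furan ring by a one-carbon ring expansion that leaves the new carbon as C3, bonded to C2 and to C4, and the closest known reactions are the dihalocarbene ring expansion of cyclic silyl enol ethers (1-siloxycycloalkenes and 1-siloxyindenes) to 2-halo enones and 2-halonaphthols and the Ciamician–Dennstedt expansion of indoles and benzofurans. The two stereocentres of 8 are transient and vanish on ring opening, so no stereocontrol is required and 10 is achiral. The step needs chemoselectivity for C2=C3 over the two alkoxyarenes, the benzylic C–H bonds and the product, which is secured by the enol ether character of that bond, by the absence of free phenols (no Reimer–Tiemann pathway) and by the electron-poor C2=C3 of 10, which does not take up a second carbene. A hydrocarbon medium and low temperature keep the heterogeneous tert-butoxide from attacking silicon before the carbene has added.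

Step 5
Reactants: 10 7,4'-bis(benzyloxy)-3-bromo-3'-methoxyflavone
Product: 12 7,4'-bis(benzyloxy)-3-hydroxy-3'-methoxyflavone, via flavone-3-boronic acid pinacol ester 11 (not isolated)
Conditions: B2pin2, Pd2(dba)3 (cat.), XPhos, KOAc, 1,4-dioxane, 90 °C; then 30% H2O2, aq. NaHCO3, THF, 0 °C → rt
Reagents that add atoms: hydrogen peroxide, OO
Why: Miyaura borylation of the alkenyl bromide (oxidative addition into C3–Br, acetate-assisted transmetalation with B2pin2) followed by the standard peroxide oxidation of the C–B bond with 1,2-shift of C3 from boron to oxygen; KOAc and bicarbonate are weak enough bases not to open the pyranone at C2.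

Step 6
Reactants: 12 7,4'-bis(benzyloxy)-3-hydroxy-3'-methoxyflavone
Product: 13 3,7,4'-trihydroxy-3'-methoxyflavone (geraldol)
Conditions: H2 (1 atm), 10% Pd/C, THF/MeOH, rt
Reagents that add atoms: none
Why: catalytic hydrogenolysis of the two benzyl aryl ethers, routinely applied to benzylated flavonols, whose conjugated tetrasubstituted C2=C3 bond should not be reduced under 1 atm of hydrogen at room temperature.

Step 7
Reactants: 13 3,7,4'-trihydroxy-3'-methoxyflavone
Product: 15 trisodium 3'-methoxyflavone-3,7,4'-triyl tris(sulfate), via tris(pyridinium) trisulfate 14 (not isolated)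
Conditions: SO3·pyridine (excess), pyridine, 60 °C; then aq. NaHCO3, 0 °C; C18 reversed-phase chromatography
Reagents that add atoms: sulfur trioxide–pyridine complex, [O-]S(=O)(=O)[n+]1ccccc1; sodium hydrogen carbonate, [Na+].OC([O-])=O
Why: O-sulfonation of phenolic and enolic hydroxyl groups with the SO3·pyridine complex; with no 5-OH present the only sluggish site is the 3-OH hydrogen-bonded to C4=O, which an excess of reagent at 60 °C should force, and bicarbonate exchange gives the stable sodium salt.

Step 8
Reactants: 15 trisodium 3'-methoxyflavone-3,7,4'-triyl tris(sulfate)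
Product: 16 2-[3-methoxy-4-(sulfooxy)phenyl]-4-oxo-4H-chromene-3,7-diyl bis(hydrogen sulfate) (target, CNP0382475.0)
Conditions: Dowex 50WX8 (H+ form), H2O, 0–5 °C; immediate freeze-drying
Reagents that add atoms: none
Why: cation exchange on a sulfonic acid resin replaces Na+ by H+; brief contact in cold dilute water and immediate freeze-drying should limit the acid-catalysed hydrolysis of the aryl and enol sulfate esters.

**Compound list**

1 | 6-hydroxybenzofuran-3(2H)-one | O=C1COc2cc(O)ccc21 | starting material
2 | 6-(benzyloxy)benzofuran-3(2H)-one | O=C1COc2cc(OCc3ccccc3)ccc21 | intermediate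
3 | 4-bromo-2-methoxyphenol | COc1cc(Br)ccc1O | starting material
4 | 1-(benzyloxy)-4-bromo-2-methoxybenzene | COc1cc(Br)ccc1OCc1ccccc1 | intermediate
5 | sodium 6-(benzyloxy)-2-[4-(benzyloxy)-3-methoxyphenyl]benzofuran-3-olate | COc1cc(-c2oc3cc(OCc4ccccc4)ccc3c2[O-])ccc1OCc1ccccc1.[Na+] | intermediate
6 | 6-(benzyloxy)-2-[4-(benzyloxy)-3-methoxyphenyl]-3-[(tert-butyldimethylsilyl)oxy]benzofuran | COc1cc(-c2oc3cc(OCc4ccccc4)ccc3c2O[Si](C)(C)C(C)(C)C)ccc1OCc1ccccc1 | intermediate
7 | bromoform | BrC(Br)Br | starting material
8 | 4-(benzyloxy)-1a-[4-(benzyloxy)-3-methoxyphenyl]-1,1-dibromo-6b-[(tert-butyldimethylsilyl)oxy]-1a,6b-dihydro-1H-cyclopropa[b]benzofuran (racemic; the cis ring fusion is the only one possible) | COc1cc(C23Oc4cc(OCc5ccccc5)ccc4C2(O[Si](C)(C)C(C)(C)C)C3(Br)Br)ccc1OCc1ccccc1 | intermediate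
9 | 7-(benzyloxy)-2-[4-(benzyloxy)-3-methoxyphenyl]-3-bromo-4-[(tert-butyldimethylsilyl)oxy]chromenylium bromide | COc1cc(-c2[o+]c3cc(OCc4ccccc4)ccc3c(O[Si](C)(C)C(C)(C)C)c2Br)ccc1OCc1ccccc1.[Br-] | intermediate
10 | 7-(benzyloxy)-2-[4-(benzyloxy)-3-methoxyphenyl]-3-bromo-4H-chromen-4-one | COc1cc(-c2oc3cc(OCc4ccccc4)ccc3c(=O)c2Br)ccc1OCc1ccccc1 | intermediate
11 | 7-(benzyloxy)-2-[4-(benzyloxy)-3-methoxyphenyl]-3-(4,4,5,5-tetramethyl-1,3,2-dioxaborolan-2-yl)-4H-chromen-4-one | COc1cc(-c2oc3cc(OCc4ccccc4)ccc3c(=O)c2B5OC(C)(C)C(C)(C)O5)ccc1OCc1ccccc1 | intermediate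
12 | 7-(benzyloxy)-2-[4-(benzyloxy)-3-methoxyphenyl]-3-hydroxy-4H-chromen-4-one | COc1cc(-c2oc3cc(OCc4ccccc4)ccc3c(=O)c2O)ccc1OCc1ccccc1 | intermediate
13 | 3,7-dihydroxy-2-(4-hydroxy-3-methoxyphenyl)-4H-chromen-4-one (geraldol) | COc1cc(-c2oc3cc(O)ccc3c(=O)c2O)ccc1O | intermediate
14 | tris(pyridinium) 2-(3-methoxy-4-sulfonatooxyphenyl)-4-oxo-4H-chromene-3,7-diyl bis(sulfate) | COc1cc(-c2oc3cc(OS(=O)(=O)[O-])ccc3c(=O)c2OS(=O)(=O)[O-])ccc1OS(=O)(=O)[O-].c1cc[nH+]cc1.c1cc[nH+]cc1.c1cc[nH+]cc1 | intermediate
15 | trisodium 2-(3-methoxy-4-sulfonatooxyphenyl)-4-oxo-4H-chromene-3,7-diyl bis(sulfate) | COc1cc(-c2oc3cc(OS(=O)(=O)[O-])ccc3c(=O)c2OS(=O)(=O)[O-])ccc1OS(=O)(=O)[O-].[Na+].[Na+].[Na+] | intermediate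
16 | 2-[3-methoxy-4-(sulfooxy)phenyl]-4-oxo-4H-chromene-3,7-diyl bis(hydrogen sulfate) | COc1cc(-c2oc3cc(OS(=O)(=O)O)ccc3c(=O)c2OS(=O)(=O)O)ccc1OS(=O)(=O)O | target

**Step count and risks**

Total step count: 8. Longest linear sequence: 7 steps (steps 1, 3, 4, 5, 6, 7, 8); step 2 is a one-step side branch.

Steps most likely to fail:

1. Step 4. The silyl group may be removed by tert-butoxide before the carbene adds, the hindered tetrasubstituted C2=C3 bond may add the carbene too slowly, or the cyclopropane may be diverted before it opens. A base-free carbene source would be the first adjustment. The fallback gives up the ring expansion and closes ring C by classical chemistry. It sets out from 4: bromine–lithium exchange (n-BuLi, THF, −78 °C) and formylation with DMF would give 4-(benzyloxy)-3-methoxybenzaldehyde F1. Claisen–Schmidt condensation of F1 with bought 1-[4-(benzyloxy)-2-hydroxyphenyl]ethanone F2 (KOH, EtOH, rt) would give the (E)-2'-hydroxychalcone F3. Algar–Flynn–Oyamada oxidation of F3 (30% H2O2, aq. NaOH, MeOH/THF, 0 °C → rt) should give the flavonol directly, since the chalcone has no 6'-substituent to divert it to an aurone. The fallback comes back to the route at 12.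

2. Step 5. Oxidative addition into the hindered C3–Br bond may be slow, and the α-boryl enone may lose boron by protodeboronation before it is oxidised, leaving the 3-unsubstituted flavone. The fallback sets out from 10 and makes the C3–O bond by cross-coupling instead. Ullmann-type etherification with benzyl alcohol (CuI, 3,4,7,8-tetramethyl-1,10-phenanthroline, Cs2CO3, toluene, 100 °C) would give 3,7-bis(benzyloxy)-2-[4-(benzyloxy)-3-methoxyphenyl]-4H-chromen-4-one F4. Hydrogenolysis of F4 under the conditions of step 6 removes all three benzyl groups, so the fallback comes back at 13 and compound 12 is skipped.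

3. Step 3. The ketone may self-condense under base before it is arylated, the coupling may stall with the electron-rich aryl bromide, or the enolate may be oxidised by traces of air before it is silylated. The fallback sets out from 2 and forms the same C2–C1' bond with reversed order of events. Silylation (TBSOTf, Et3N, CH2Cl2, 0 °C) would give 6-(benzyloxy)-3-[(tert-butyldimethylsilyl)oxy]benzofuran F5. Deprotonation of its C2–H (n-BuLi, THF, −78 °C) would give the 2-lithiobenzofuran F6, which is transmetalated at once with ZnCl2 to the benzofuran-2-ylzinc chloride F7, so that a silyl shift from oxygen to carbon is not given time. Negishi coupling of F7 with 4 (Pd(PPh3)4, THF, 50 °C) comes back to the route at 6.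

**Further compounds**

F1 | step 4 | 4-(benzyloxy)-3-methoxybenzaldehyde | COc1cc(C=O)ccc1OCc1ccccc1
F2 | step 4 | 1-[4-(benzyloxy)-2-hydroxyphenyl]ethanone (bought) | CC(=O)c1ccc(OCc2ccccc2)cc1O
F3 | step 4 | (E)-1-[4-(benzyloxy)-2-hydroxyphenyl]-3-[4-(benzyloxy)-3-methoxyphenyl]prop-2-en-1-one | COc1cc(/C=C/C(=O)c2ccc(OCc3ccccc3)cc2O)ccc1OCc1ccccc1
F4 | step 5 | 3,7-bis(benzyloxy)-2-[4-(benzyloxy)-3-methoxyphenyl]-4H-chromen-4-one | COc1cc(-c2oc3cc(OCc4ccccc4)ccc3c(=O)c2OCc5ccccc5)ccc1OCc1ccccc1
F5 | step 3 | 6-(benzyloxy)-3-[(tert-butyldimethylsilyl)oxy]benzofuran | CC(C)(C)[Si](C)(C)Oc1coc2cc(OCc3ccccc3)ccc12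
F6 | step 3 | [6-(benzyloxy)-3-[(tert-butyldimethylsilyl)oxy]benzofuran-2-yl]lithium | [Li]c1oc2cc(OCc3ccccc3)ccc2c1O[Si](C)(C)C(C)(C)C
F7 | step 3 | [6-(benzyloxy)-3-[(tert-butyldimethylsilyl)oxy]benzofuran-2-yl]zinc chloride | Cl[Zn]c1oc2cc(OCc3ccccc3)ccc2c1O[Si](C)(C)C(C)(C)C
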